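**Assumption:** genipin, a catalogue chemical with configuration (1R,4aS,7aS), is accepted as a commercial starting material. A check of the SMILES shows it has the same spatial arrangement at C1, C5 and C9 as the target.

**Convention:** iridoid numbering is used. C1 is the acetal carbon, followed by O2, C3=C4, C5, C6, C7, C8 and C9. C10 is the CH2 on C8 and C11 is the carbon on C4. β is the face carrying H5 and H9, which is the convex face. The target is 1β-O-acyl, 7β-OH, 8α-OH, 8β-CH2O-acyl, i.e. (1S,4aS,6S,7R,7aS). The 7,8-diol is therefore trans, so a syn-dihydroxylation cannot be used.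

## Retrosynthetic overview

1. The last step is a global desilylation. The C10 (Z)-p-coumarate and the C1 isovalerate are disconnected as two late O-acylations, C10 first and then C1 after selective removal of an anomeric TES group.
2. The C11 CH2OH and the free 8,10-diol both come from a single DIBAL-H operation on a methyl ester that also carries a spiro cyclic carbonate.
3. The trans-7β,8α-diol comes from convex-face epoxidation of C7=C8, then 5-exo opening at C8 with inversion by the C10 O-Boc group. The epoxide oxygen stays on C7.
4. Ring order: no skeletal ring is built. The cis-fused cyclopenta[c]pyran comes intact from genipin. Only two temporary rings are made, the oxirane and then the spiro-1,3-dioxolan-2-one, and both are opened again.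
5. The (Z)-acid comes from Lindlar semihydrogenation of an arylpropiolic acid, which comes from an aryl acetylene and CO2.

## Route

**Step 1**
Reactants: 1, genipin
Product: 2, 10-O-Boc-genipin (C10 tert-butyl carbonate; 1β-OH lactol free)
Conditions: Boc2O (1.1 equiv), DMAP (0.1 equiv), CH2Cl2, −10 → 0 °C
Reagents that add atoms: di-tert-butyl dicarbonate, CC(C)(C)OC(=O)OC(=O)OC(C)(C)C
Why: This is a chemoselective O-acylation (carbonate formation) in which the unhindered primary allylic C10-OH outcompetes the secondary, less nucleophilic hemiacetal OH, and no stereocentre is touched.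

**Step 2**
Reactants: 2
Product: 3, 1β-O-TES-10-O-Boc-genipin
Conditions: TESCl, imidazole, CH2Cl2, 0 °C
Reagents that add atoms: chlorotriethylsilane, CC[Si](Cl)(CC)CC
Why: Silyl protection of the lactol through its dominant 1β anomer blocks ring opening and over-reduction in Step 5, and TES is chosen because it can later be removed in the presence of TBS.

**Step 3**
Reactants: 3
Product: 4, the 7β,8β-epoxide of 3 (oxirane O on the H5/H9 face; CH2OBoc on C8 pushed to α)
Conditions: mCPBA, NaHCO3, CH2Cl2, 0 °C → rt
Reagents that add atoms: mCPBA, OOC(=O)c1cccc(Cl)c1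
Why: In this Prilezhaev epoxidation C7=C8 is the only nucleophilic alkene, because C3=C4 is a push-pull β-alkoxyacrylate, and the peracid attacks the convex β face away from the folded dihydropyran, which sets the C7–O bond as β.

**Step 4**
Reactants: 4
Product: 5, methyl ester bearing 1β-OTES, 7β-OTBS and an 8α-O,10-O cyclic carbonate (spiro-1,3-dioxolan-2-one at C8, C10 now β)
Conditions: TBSOTf (1.3 equiv), 2,6-di-tert-butyl-4-methylpyridine, CH2Cl2, −78 → −20 °C
Reagents that add atoms: TBSOTf, CC(C)(C)[Si](C)(C)OS(=O)(=O)C(F)(F)F
Why: In this silyl-triflate-activated epoxide opening with neighbouring-group participation, the Boc carbonyl O attacks the tertiary C8 in a 5-exo mode from the α face with inversion and loses isobutene, so C8 becomes 8α-O/10β and the silylated epoxide oxygen remains as 7β-OTBS.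

**Step 5**
Reactants: 5
Product: 6, triol with 1β-OTES, 7β-OTBS, 8α-OH, 10-OH and 11-OH
Conditions: DIBAL-H (8 equiv), CH2Cl2, −78 → −20 °C; aq. Rochelle salt
Reagents that add atoms: none
Why: DIBAL-H effects 1,2-reduction of the β-alkoxyacrylate to the allylic alcohol and reductive cleavage of the cyclic carbonate in one operation, while the silyl ethers, the silyl acetal and all stereocentres are untouched.

**Step 6**
Reactants: 6
Product: 7, 11-O-TBS diol (8α-OH and 10-OH free)
Conditions: TBSCl (1.05 equiv), imidazole, CH2Cl2, −20 → 0 °C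
Reagents that add atoms: TBSCl, CC(C)(C)[Si](C)(C)Cl
Why: This sterically controlled monosilylation takes the open primary allylic C11-OH, because C10-OH is neopentyl and flanked by the 7β-OTBS and 1-OTES groups and the tertiary C8-OH is inert.

**Step 7**
Reactants: 8, tert-butyl(4-ethynylphenoxy)dimethylsilane
Product: 9, 3-[4-(TBSO)phenyl]prop-2-ynoic acid
Conditions: n-BuLi, THF, −78 °C; CO2; cold aq. citric acid
Reagents that add atoms: carbon dioxide, O=C=O
Why: Carboxylation of the lithium acetylide proceeds cleanly, and the aryl silyl ether survives low-temperature BuLi and a mildly acidic work-up.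

**Step 8**
Reactants: 9
Product: 10, (Z)-3-[4-(TBSO)phenyl]prop-2-enoic acid
Conditions: H2 (1 atm, stopped at 1 equiv), Lindlar catalyst, quinoline, EtOAc, rt, dark
Reagents that add atoms: none
Why: Lindlar semihydrogenation delivers both hydrogens syn to the alkyne, which fixes the Z alkene geometry.

**Step 9**
Reactants: 7 and 10
Product: 11, 10-O-[(Z)-4-TBSO-cinnamoyl] ester of 7 (8α-OH free)
Conditions: EDC·HCl, DMAP, CH2Cl2, 0 °C → rt, dark
Reagents that add atoms: acid 10, OC(=O)/C=C\c1ccc(O[Si](C)(C)C(C)(C)C)cc1
Why: In this Steglich esterification the only acylable hydroxyl is the primary C10-OH, the tertiary 8-OH does not react, and mild, light-free conditions preserve the Z alkene.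

**Step 10**
Reactants: 11
Product: 12, C1 lactol (drawn as 1β-OH; the anomers equilibrate), with all three TBS groups retained
Conditions: HF·pyridine buffered with excess pyridine, THF, 0 °C, about 1 h; NaHCO3 quench
Reagents that add atoms: none
Why: This selective desilylation works because TES on a lactol oxygen cleaves far faster than alkyl TBS ethers, and aryl TBS ethers are especially slow to cleave under acidic fluoride.

**Step 11**
Reactants: 12 and 13, isovaleric anhydride
Product: 14, 7,11,4'-tris-O-TBS-luzonoid D (1β-O-isovaleryl, 1S)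
Conditions: 13 (1.5 equiv), Et3N, cat. DMAP, CH2Cl2, −20 → 0 °C
Reagents that add atoms: 3-methylbutanoic anhydride, CC(C)CC(=O)OC(=O)CC(C)C
Why: In this DMAP-catalysed lactol acylation under anomeric equilibration, the exposed convex-face β-OH is acylated preferentially because the α face lies under the cyclopentane, which sets C1, and the tertiary 8-OH is untouched.

**Step 12**
Reactants: 14
Product: 15, luzonoid D
Conditions: Et3N·3HF (excess), MeCN/THF, rt, dark, plastic vessel; pH 7 buffer work-up
Reagents that add atoms: none
Why: Near-neutral global fluoride desilylation removes the aryl, primary allylic and secondary TBS groups without cleaving the acylal, migrating the C10 ester, ionising the C11 allylic alcohol or isomerising the Z alkene.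

## Compound list

| No. | Name | SMILES | Role |
|---|---|---|---|
| 1 | genipin | O[C@@H]1OC=C(C(=O)OC)[C@H]2CC=C(CO)[C@@H]12 | starting material |
| 2 | 10-O-Boc-genipin | O[C@@H]1OC=C(C(=O)OC)[C@H]2CC=C(COC(=O)OC(C)(C)C)[C@@H]12 | intermediate |
| 3 | 1-O-TES-10-O-Boc-genipin | CC[Si](CC)(CC)O[C@@H]1OC=C(C(=O)OC)[C@H]2CC=C(COC(=O)OC(C)(C)C)[C@@H]12 | intermediate |
| 4 | 7β,8β-epoxide | CC[Si](CC)(CC)O[C@@H]1OC=C(C(=O)OC)[C@H]2C[C@@H]3O[C@]3(COC(=O)OC(C)(C)C)[C@@H]12 | intermediate |
| 5 | 7β-OTBS 8α,10-spiro-carbonate | CC[Si](CC)(CC)O[C@@H]1OC=C(C(=O)OC)[C@H]2C[C@H](O[Si](C)(C)C(C)(C)C)[C@]3(COC(=O)O3)[C@@H]12 | intermediate |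
| 6 | 8,10,11-triol | CC[Si](CC)(CC)O[C@@H]1OC=C(CO)[C@H]2C[C@H](O[Si](C)(C)C(C)(C)C)[C@](O)(CO)[C@@H]12 | intermediate |
| 7 | 11-O-TBS 8,10-diol | CC[Si](CC)(CC)O[C@@H]1OC=C(CO[Si](C)(C)C(C)(C)C)[C@H]2C[C@H](O[Si](C)(C)C(C)(C)C)[C@](O)(CO)[C@@H]12 | intermediate |
| 8 | tert-butyl(4-ethynylphenoxy)dimethylsilane | C#Cc1ccc(O[Si](C)(C)C(C)(C)C)cc1 | starting material |
| 9 | 3-[4-(TBSO)phenyl]propiolic acid | OC(=O)C#Cc1ccc(O[Si](C)(C)C(C)(C)C)cc1 | intermediate |
| 10 | (Z)-4-TBSO-cinnamic acid | OC(=O)/C=C\c1ccc(O[Si](C)(C)C(C)(C)C)cc1 | intermediate |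
| 11 | C10 (Z)-coumarate, 1-OTES | CC[Si](CC)(CC)O[C@@H]1OC=C(CO[Si](C)(C)C(C)(C)C)[C@H]2C[C@H](O[Si](C)(C)C(C)(C)C)[C@](O)(COC(=O)/C=C\c3ccc(O[Si](C)(C)C(C)(C)C)cc3)[C@@H]12 | intermediate |
| 12 | C1 lactol | O[C@@H]1OC=C(CO[Si](C)(C)C(C)(C)C)[C@H]2C[C@H](O[Si](C)(C)C(C)(C)C)[C@](O)(COC(=O)/C=C\c3ccc(O[Si](C)(C)C(C)(C)C)cc3)[C@@H]12 | intermediate |
| 13 | isovaleric anhydride | CC(C)CC(=O)OC(=O)CC(C)C | starting material |
| 14 | tris-TBS luzonoid D | CC(C)CC(=O)O[C@@H]1OC=C(CO[Si](C)(C)C(C)(C)C)[C@H]2C[C@H](O[Si](C)(C)C(C)(C)C)[C@](O)(COC(=O)/C=C\c3ccc(O[Si](C)(C)C(C)(C)C)cc3)[C@@H]12 | intermediate |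
| 15 | luzonoid D | CC(C)CC(=O)O[C@@H]1OC=C(CO)[C@H]2C[C@H](O)[C@](O)(COC(=O)/C=C\c3ccc(O)cc3)[C@@H]12 | target |

## Summary

**Total step count:** 12

**Longest linear sequence:** 10 steps from genipin (Steps 1–6 and 9–12). The acid fragment takes 2 steps (Steps 7–8).

**Three steps most likely to fail**

1. **Step 4, together with the facial outcome of Step 3.** The risks are α-face epoxidation, cationic rearrangement, or attack at C7 instead of C8.
   Fallback: drop the participation strategy and go through the opposite epoxide.
   - Treat a 10-O-silyl analogue with NBS/H2O to give the 8α-OH/7β-Br bromohydrin.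
   - Close it with base to the 7α,8α-epoxide.
   - Open that epoxide at the secondary C7 from the convex β face with an external carboxylate such as CsOAc. This converges on the same 7β-O/8α-OH array.

2. **Step 9.** The neopentyl C10-OH is hindered, and the activated Z-acid may undergo DMAP-induced Z→E isomerisation.
   Fallback: build the alkene on the substrate.
   - Acylate C10-OH with the small bis(2,2,2-trifluoroethyl)phosphonoacetic acid.
   - Run a Still–Gennari olefination with 4-(TBSO)benzaldehyde (KHMDS/18-crown-6, −78 °C).

3. **Step 12.** The hindered 7-OTBS must be removed in the presence of the acid-labile enol ether/allylic alcohol and the acylal.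
   Fallback: carry C11 as an aldehyde instead of a silyl ether.
   - Replace Step 6 with an allylic-selective MnO2 oxidation, which keeps the enol ether as a deactivated vinylogous formate.
   - Carry out both acylations and the HF desilylations at the aldehyde stage.
   - Finish with a Luche reduction (NaBH4/CeCl3, −78 °C) as the last step.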